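The slowness of Wednesday's flask comes early: its Za stops falling with over a third still there, although Zb was charged at 3.00 times cZa.

the same everywhere: Za 0.10 M
- Wednesday's: Zb 0.30 M; temperature 110 °C; the very flask that is asked about, followed so far
- Tuesday's: Zb 0.30 M; temperature 105 °C; run made earlier
- flask: Zb 0.300 M; temperature 110 °C; time 40 h

| run | time / h | Zd / % | Za / % |
|---|---|---|---|
| Wednesday's | 1.33 | 30 | 63 |
| Wednesday's | 4.00 | 39 | 49 |
| Wednesday's | 6.00 | 43 | 45 |
| Wednesday's | 10.0 | 48 | 38 |
| Wednesday's | 15.0 | 50 | 39 |
| Wednesday's | 20.0 | 51 | 35 |
| Wednesday's | 25.0 | 50 | 37 |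
| Tuesday's | 1.33 | 27 | 69 |
| Tuesday's | 4.00 | 34 | 54 |
| Tuesday's | 6.00 | 42 | 48 |
| Tuesday's | 10.0 | 46 | 43 |
| Tuesday's | 15.0 | 52 | 40 |
| Tuesday's | 20.0 | 51 | 35 |
| Tuesday's | 25.0 | 51 | 39 |

(each reading ± 1.5 percentage points)

- blue: change nothing and wait 3.0 d more
- amber: at 40 h take out 90% of the Zd then present, then wait 3.0 d
- grey: at 40 h add Zb, 50.0% of the amount charged, then wait 3.0 d
- ochre: at 40 h raise the temperature by 20 K, then wait 3.0 d

- Zd that was removed still counts
- the numbers in the tables scatter with a standard deviation of 1.5 percentage points
- what may be going on: Za + Zb -> Zd; Za + Zb -> Ze; 2 Zb -> Zc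
- additions bring no volume worth counting

* Zd, in percent of the Za first charged, at 40 h
* the remedy with the largest gain of Zd, or "none" below 2 percentage points (blue / amber / grey / ochre / none)
* Zd present, with what was taken out counted in, in percent of the Za first charged, after blue
* Zd present, with what was taken out counted in, in percent of the Za first charged, after ochre

I count turnovers. Wednesday's late readings give 0.994: this is the turnover count n, the natural logarithm of Za charged over Za left. Its rate is k·cZb, with k covering both steps from Za. Of the Za gone, Zd takes 79.9% in these readings.

In one extreme, cZb holds at its charge, the pseudo-first-order case. The first reading gives 0.347 /h, so n reaches 13.9 by 40 h, and Zd ends near 79.9%. In the other extreme, cZb is gone by the late readings, n stops at its late value, and Zd stays at 50.3%.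

The readings lie beside the second. Between 4.00 h and 25.0 h the count runs at 0.0134 /h, so these readings put the mean cZb of that span about 25.9 times below its mean up to the first reading. From 10.0 h on, n rises 0.0267, less than its scatter of 0.0405.

So I commit to about 50.3% now, and about the same after blue and ochre, since the late count moves less than its scatter. The listed steps hold no way back, so amber gains little too. Grey brings new Zb. Taking the count in proportion to the charge, it adds 12 percentage points of Zd.

The forecast gives 52% now, 55% after blue and 58% after ochre, above my figure, and picks grey: “Fresh Zb restarts the reaction”.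

The flask gives 52.2% now, with Zb at 0.105% of its charge. It gives 52.4% after blue and 52.4% after ochre. The gains are 0.25 points for blue, 0.25 points for amber, 0.23 points for ochre and 20 points for grey.

    Za + Zb → Zd (k = 2.00 /M/h, Ea = 81.0 kJ/mol)
    Za + Zb → Ze (k = 0.480 /M/h, Ea = 103 kJ/mol)
    2 Zb → Zc (k = 3.40 /M/h, Ea = 92.0 kJ/mol)
    (constants at 110 °C)

The neighbour flask is charged with 0.075 M of Zb, a quarter of the recipe's Zb. In proportion to the charge, its count is 0.249, which leaves Za at 78.0% and gives Zd 17.6%. This neighbour ends with Za at 61.9%, so its count is 0.480, about half of n. Its Zb stands at 0.0408% of its own charge. Zd takes 80.6% of the Za gone and stands at 30.7%.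

The data were computed with made-up constants, noise included.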